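**Retrosynthetic overview**

1. Target 27 ⇐ O9 desilylation and allylic oxidation of isopropenyl lactone 24 ⇐ dehydration of carbinol 23 ⇐ base-induced shift of the isobutyryl group from C11 to O6 (retro-Claisen) in the α-methyl-α-isobutyryl lactone 21.
2. 21 ⇐ formal hydrate of the dihydrofuran-fused lactone 17 ⇐ Cloke–Wilson ring expansion of cyclopropane lactone 16 ⇐ rhodium carbenoid cyclopropanation of C6=C7 by the O8-tethered diazo β-keto ester 15.
3. 15 ⇐ allylic alcohol 12 ⇐ epoxide/selenoxide transposition of the Diels–Alder cyclohexene 4 ⇐ silyloxydiene 2 + formyl crotonate 3.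
4. Ring order: cyclohexene (Diels–Alder); γ-lactone and cyclopropane together (key step); cyclopropane expanded to a dihydrofuran; dihydrofuran opened again by the acyl shift, leaving the lactone.
5. Feature the strategy rests on: C11 on C7 is flanked by the two oxygens O8 and O6, all on one face of the C5–C10 ring, so the lactone carbonyl C12 and the isobutyryl carbonyl are brought in as the two acyl groups of one β-keto ester carbon (C11) hung from O8.

Key step: step 11

Remark: locants follow the elemane skeleton (ring C5–C10, lactone C11/C12, each oxygen numbered after its carbon) and β is the ring face of the C10 methyl group; the catalyst antipode in step 2 is the one that the formyl C–H···O binding model assigns to the (1R,5R,6S) adduct, taken here to be the (S)-prolinol-derived one.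

**Route**

Step 1
Reactants: 1 crotonaldehyde
Product: 2 (E)-1-(tert-butyldimethylsilyloxy)buta-1,3-diene
Conditions: TBSOTf, Et3N, Et2O, 0 °C to rt
Reagents that add atoms: tert-butyldimethylsilyl triflate, CC(C)(C)[Si](C)(C)OS(=O)(=O)C(F)(F)F
Why: Silyl dienol ether formation, in which O-silylation of the enal and γ-deprotonation by the amine give the extended silyl enol ether, the E isomer predominating and being the only one that reacts in the cycloaddition.

Step 2
Reactants: 2 (E)-1-(tert-butyldimethylsilyloxy)buta-1,3-diene; 3 ethyl (2E)-3-methyl-4-oxobut-2-enoate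
Product: 4 Diels–Alder adduct, ethyl (1R,5R,6S)-5-(tert-butyldimethylsilyloxy)-6-formyl-6-methylcyclohex-3-ene-1-carboxylate (C10 β-methyl and α-formyl, C9 α-OTBS, C5 β-ester, C7=C8)
Conditions: (S)-3,3-diphenyl-1-(o-tolyl)tetrahydro-1H,3H-pyrrolo[1,2-c][1,3,2]oxazaborole·Tf2NH (20 mol%), CH2Cl2, −78 °C
Reagents that add atoms: none
Why: Catalytic asymmetric Diels–Alder reaction in which the oxazaborolidinium ion binds the formyl group of 3, so that the diene CH2 terminus bonds to the carbon β to the formyl group (silyloxy carbon C9 next to the quaternary C10), the formyl group reacts endo and ends cis to the silyloxy group of the E diene, the E dienophile keeps methyl and ester cis, and the shielded enal face sets the absolute configuration of C5, C9 and C10.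

Step 3
Reactants: 4 Diels–Alder adduct
Product: 5 vinyl ester (as 4, with the C10 formyl group turned into an α-vinyl group)
Conditions: Ph3PCH3Br, KN(SiMe3)2, THF, 0 °C; then 4, −78 °C to rt
Reagents that add atoms: methylenetriphenylphosphorane (from methyltriphenylphosphonium bromide and KN(SiMe3)2), C=P(c1ccccc1)(c1ccccc1)c1ccccc1
Why: Wittig methylenation of a hindered but non-enolisable aldehyde, which leaves the ester alone and changes no stereocentre.

Step 4
Reactants: 5 vinyl ester
Product: 7 tertiary carbinol (C5 β-CMe2OH), via methyl ketone 6 (not isolated)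
Conditions: MeMgBr (excess), THF, 0 °C to 40 °C
Reagents that add atoms: methylmagnesium bromide, C[Mg]Br
Why: Double Grignard addition, the first equivalent giving the methyl ketone by loss of ethoxide and the second adding to it, with excess reagent and warming to carry this hindered ester through and no stereocentre touched.

Step 5
Reactants: 7 tertiary carbinol
Product: 8 bis-silyl ether (C5 β-CMe2OSiEt3, C9 α-OTBS, C10 β-methyl and α-vinyl, C7=C8)
Conditions: Et3SiOTf, 2,6-lutidine, CH2Cl2, −78 °C to 0 °C
Reagents that add atoms: triethylsilyl triflate, CC[Si](CC)(CC)OS(=O)(=O)C(F)(F)F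
Why: Silyl ether formation with a silyl triflate, reactive enough for the hindered tertiary hydroxyl; the triethylsilyl group is chosen to last until after the acyl shift and still come off later beside the C9 TBS ether.

Step 6
Reactants: 8 bis-silyl ether
Product: 9 C7–C8 β-epoxide (epoxide oxygen anti to the C9 silyloxy group)
Conditions: mCPBA, NaHCO3, CH2Cl2, 0 °C
Reagents that add atoms: 3-chloroperoxybenzoic acid, OOC(=O)c1cccc(Cl)c1
Why: Prilezhaev epoxidation in which the cis ring alkene reacts ahead of the monosubstituted vinyl group and the peracid should approach the β face, anti to the pseudoaxial allylic silyloxy group at C9, which sets C8 (oxygen β) and C7.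

Step 7
Reactants: 9 β-epoxide
Product: 10 hydroxy selenide (C8 β-OH, C7 α-SePh)
Conditions: (PhSe)2, NaBH4, EtOH, rt; then 9, reflux
Reagents that add atoms: sodium benzeneselenolate (from diphenyl diselenide and NaBH4), [Na+].[Se-]c1ccccc1
Why: Epoxide opening by a selenolate (SN2, trans-diaxial Fürst–Plattner opening), with attack at C7 from the α face, remote from the C9 silyloxy group and through the chair that keeps the C5 substituent equatorial, so that C7 carries the α-selenide and the C8 oxygen stays β.

Step 8
Reactants: 10 hydroxy selenide
Product: 12 allylic alcohol (C8 β-OH, C6=C7), via selenoxide 11 (not isolated)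
Conditions: 30% H2O2, pyridine, THF, 0 °C to rt
Reagents that add atoms: hydrogen peroxide, OO (its oxygen is carried by selenoxide 11 only and leaves again with selenium)
Why: Selenoxide syn-elimination, in which oxidation at selenium and loss of PhSeOH toward C6 (elimination toward the hydroxyl-bearing C8 is disfavoured) moves the alkene to C6=C7 and leaves C8 untouched, pyridine suppressing epoxidation by peroxyseleninic acid.

Step 9
Reactants: 12 allylic alcohol; 13 methyl 4-methyl-3-oxopentanoate
Product: 14 O8 β-keto ester (4-methyl-3-oxopentanoate of 12)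
Conditions: DMAP, toluene, reflux, 4 Å molecular sieves
Reagents that add atoms: none
Why: DMAP-promoted transesterification of a β-keto ester, driven by removal of methanol, which acylates the hindered C8 hydroxyl without touching any stereocentre.

Step 10
Reactants: 14 O8 β-keto ester
Product: 15 O8 2-diazo-4-methyl-3-oxopentanoate
Conditions: 4-acetamidobenzenesulfonyl azide, Et3N, MeCN, 0 °C to rt
Reagents that add atoms: 4-acetamidobenzenesulfonyl azide, CC(=O)Nc1ccc(cc1)S(=O)(=O)N=[N+]=[N-]
Why: Regitz diazo transfer to the doubly activated methylene group.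

Step 11
Reactants: 15 O8 diazo β-keto ester
Product: 16 cyclopropane-fused γ-lactone (C11 bonded to C7 and C6 on the β face, lactone C12(=O)–O8, isobutyryl group on C11)
Conditions: Rh2(OAc)4 (2 mol%), CH2Cl2, reflux, slow addition of 15
Reagents that add atoms: none
Why: Loss of N2 from 15 at Rh2(OAc)4 (divalent rhodium) gives an electrophilic acceptor/acceptor carbenoid whose carbon, the future C11, adds in a concerted, asynchronous [2+1] manner across the cis alkene C6=C7 and forms C7–C11 and C6–C11 suprafacially. The closest known reaction type is the intramolecular cyclopropanation of allylic α-diazo-β-keto esters, cyclohex-2-enyl esters included, by rhodium or copper carbenoids to 3-oxabicyclo[3.1.0]hexan-2-ones. The γ-lactone closes as a five-membered ring by bonding of C11 to the proximal alkene carbon C7, since the three-atom O8–C12–C11 tether cannot span to C6 first, and the cyclopropane closes by the second bond to C6. The new stereocentres C7, C6 and C11 are all fixed by the C8 stereocentre, because the tether hangs from the β oxygen O8 and the addition is cis, so both new bonds lie on the β face and the lactone is cis-fused. The step needs cyclopropanation in preference to insertion into the C9–H bond and to reaction at the C10 vinyl group: the electron-rich cis-disubstituted π bond is the favoured partner of this carbenoid, C9–H is crowded by the quaternary C10 and the silyloxy group, and the vinyl group lies on the α face out of reach.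

Step 12
Reactants: 16 cyclopropane-fused γ-lactone
Product: 17 dihydrofuran-fused lactone (O6 β on C6, enol ether C11=C(iPr)–O6 conjugated with the lactone carbonyl)
Conditions: MgI2 (0.3 equiv), toluene, 80 °C
Reagents that add atoms: none
Why: Cloke–Wilson rearrangement of a 1-acyl cyclopropanecarboxylate under MgI2 catalysis, in which magnesium chelation lets iodide open the exocyclic bond C6–C11 by SN2 attack at C6 (opening at C7 is disfavoured by the adjacent C8 acyloxy group and the ring fusion) and the ketone enolate oxygen then displaces iodide (5-exo-tet), the two inversions giving the C6–O6 bond on the β face with overall retention.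

Step 13
Reactants: 17 dihydrofuran-fused lactone
Product: 18 bromo hemiketal (C11–Br on the convex face, hemiketal carbon C(OH)(iPr) between C11 and O6)
Conditions: NBS, THF–H2O, 0 °C
Reagents that add atoms: N-bromosuccinimide, O=C1CCC(=O)N1Br; water, O
Why: Bromohydration of an enol ether (bromonium transfer to the nucleophilic C11 on the open convex face, water capturing the oxocarbenium carbon held by O6) breaks the stable push-pull enol ether irreversibly under neutral conditions, whereas aqueous acid strong enough to protonate it would also strip the triethylsilyl ether and let the freed carbinol trap the cation as a bridged ketal; the C11 configuration is dictated by the bowl-shaped ring fusion.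

Step 14
Reactants: 18 bromo hemiketal
Product: 19 hemiketal (ring form of the C6-hydroxy α-isobutyryl lactone, C11–H)
Conditions: Bu3SnH, Et3B (cat.), air, toluene, 0 °C to rt
Reagents that add atoms: none
Why: Radical dehalogenation with a tin hydride, the α-carbonyl C11 radical taking hydrogen from the convex face, which gives the formal hydrate of 17 without acid or base that could dehydrate it back or start the acyl shift before C11 is methylated.

Step 15
Reactants: 19 hemiketal
Product: 21 C11-methyl hemiketal (ring form of the C6-hydroxy α-methyl-α-isobutyryl lactone, methyl on the convex face), via sodium enolate 20 (not isolated)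
Conditions: NaH (1.0 equiv), THF–DMF, 0 °C; then MeI
Reagents that add atoms: iodomethane, CI
Why: C-alkylation of a β-keto lactone enolate, in which one equivalent of NaH opens the hemiketal to the stabilised enolate (the thermodynamic anion, so the acyl shift cannot run ahead) and MeI attacks C11 from the convex face, setting the quaternary C11 with methyl outside and the isobutyryl group inside next to the C6 hydroxyl, onto which it closes again.

Step 16
Reactants: 21 C11-methyl hemiketal
Product: 22 α-methyl lactone with O6 isobutyrate (C11 methyl on the convex face, trans to C6; carbinol still as triethylsilyl ether, O9 as TBS ether)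
Conditions: DBU, toluene, 80 °C
Reagents that add atoms: none
Why: Intramolecular retro-Claisen fragmentation (C-to-O acyl shift), in which the hemiketal alkoxide of the non-enolisable β-keto lactone breaks the C11–CO bond to leave the isobutyryl group on O6 and a lactone enolate, and continued heating with DBU should equilibrate C11 to the more stable epimer with methyl on the convex face.

Step 17
Reactants: 22 α-methyl lactone with O6 isobutyrate
Product: 23 carbinol (free C5 β-CMe2OH, C6 β-isobutyrate, α-methyl lactone, O9 TBS ether)
Conditions: HF·pyridine, pyridine, THF, 0 °C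
Reagents that add atoms: none
Why: Selective desilylation, buffered HF·pyridine cleaving the triethylsilyl ether well before the hindered secondary TBS ether at C9; the carbinol is freed only now because a free hydroxyl here would have trapped the ketone of 19 or 21 as a bridged ketal and stopped the acyl shift.

Step 18
Reactants: 23 carbinol
Product: 24 isopropenyl lactone (C5 β-isopropenyl)
Conditions: Burgess reagent, toluene, 60 °C
Reagents that add atoms: none
Why: Burgess dehydration (syn elimination of the sulfamate ester), in which the six methyl hydrogens are reached far more easily than the single C5–H, which is flanked by the quaternary C10 and the C6 ester and would give a strained tetrasubstituted alkene, so the isopropenyl isomer should predominate.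

Step 19
Reactants: 24 isopropenyl lactone
Product: 25 allylic alcohol (C5 β-(3-hydroxyprop-1-en-2-yl)); any enal formed directly is carried along
Conditions: SeO2 (cat.), t-BuOOH, CH2Cl2, rt
Reagents that add atoms: selenium dioxide, O=[Se]=O (transfers the oxygen); tert-butyl hydroperoxide, CC(C)(C)OO (terminal oxidant)
Why: Allylic oxidation with SeO2/t-BuOOH (ene reaction then [2,3]-sigmatropic shift), in which the isopropenyl methyl group is oxidised in preference to the C5 methine, the vinyl group has no allylic hydrogen, and the double bond returns to its place.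

Step 20
Reactants: 25 allylic alcohol
Product: 26 enal, the O9 TBS ether of the target
Conditions: MnO2, CH2Cl2, rt
Reagents that add atoms: none
Why: MnO2 oxidation of an allylic alcohol, selective for this primary allylic position, which completes the 2-substituted acrolein.

Step 21
Reactants: 26 enal
Product: 27 target CNP0198892.2
Conditions: HF·pyridine, THF, rt
Reagents that add atoms: none
Why: Fluoride-mediated desilylation under mildly acidic conditions, which frees the C9 hydroxyl without base that could add to the enal, epimerise C11 or move the acyl groups.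

**Compound list**

1 | crotonaldehyde, (E)-but-2-enal | C/C=C/C=O | starting material
2 | (E)-1-(tert-butyldimethylsilyloxy)buta-1,3-diene | C=C/C=C/O[Si](C)(C)C(C)(C)C | intermediate
3 | ethyl (2E)-3-methyl-4-oxobut-2-enoate | CCOC(=O)/C=C(\C)C=O | starting material
4 | Diels–Alder adduct, ethyl (1R,5R,6S)-5-(tert-butyldimethylsilyloxy)-6-formyl-6-methylcyclohex-3-ene-1-carboxylate | O=C[C@]1(C)[C@H](O[Si](C)(C)C(C)(C)C)C=CC[C@H]1C(=O)OCC | intermediate
5 | vinyl ester (C10 α-vinyl, β-methyl; C5 β-CO2Et) | C=C[C@]1(C)[C@H](O[Si](C)(C)C(C)(C)C)C=CC[C@H]1C(=O)OCC | intermediate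
6 | methyl ketone (C5 β-acetyl) | C=C[C@]1(C)[C@H](O[Si](C)(C)C(C)(C)C)C=CC[C@H]1C(C)=O | intermediate
7 | tertiary carbinol (C5 β-CMe2OH) | C=C[C@]1(C)[C@H](O[Si](C)(C)C(C)(C)C)C=CC[C@H]1C(C)(C)O | intermediate
8 | bis-silyl ether (C5 β-CMe2OSiEt3, C9 α-OTBS, C7=C8) | C=C[C@]1(C)[C@H](O[Si](C)(C)C(C)(C)C)C=CC[C@H]1C(C)(C)O[Si](CC)(CC)CC | intermediate
9 | C7–C8 β-epoxide | C=C[C@]1(C)[C@H](O[Si](C)(C)C(C)(C)C)[C@H]2O[C@H]2C[C@H]1C(C)(C)O[Si](CC)(CC)CC | intermediate
10 | hydroxy selenide (C8 β-OH, C7 α-SePh) | C=C[C@]1(C)[C@H](O[Si](C)(C)C(C)(C)C)[C@@H](O)[C@H]([Se]c2ccccc2)C[C@H]1C(C)(C)O[Si](CC)(CC)CC | intermediate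
11 | selenoxide of 10 (selenium configuration not defined) | C=C[C@]1(C)[C@H](O[Si](C)(C)C(C)(C)C)[C@@H](O)[C@H]([Se](=O)c2ccccc2)C[C@H]1C(C)(C)O[Si](CC)(CC)CC | intermediate
12 | allylic alcohol (C8 β-OH, C6=C7) | C=C[C@]1(C)[C@H](O[Si](C)(C)C(C)(C)C)[C@@H](O)C=C[C@H]1C(C)(C)O[Si](CC)(CC)CC | intermediate
13 | methyl 4-methyl-3-oxopentanoate | COC(=O)CC(=O)C(C)C | starting material
14 | O8 4-methyl-3-oxopentanoate of 12 | C=C[C@]1(C)[C@H](O[Si](C)(C)C(C)(C)C)[C@@H](OC(=O)CC(=O)C(C)C)C=C[C@H]1C(C)(C)O[Si](CC)(CC)CC | intermediate
15 | O8 2-diazo-4-methyl-3-oxopentanoate | C=C[C@]1(C)[C@H](O[Si](C)(C)C(C)(C)C)[C@@H](OC(=O)C(=[N+]=[N-])C(=O)C(C)C)C=C[C@H]1C(C)(C)O[Si](CC)(CC)CC | intermediate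
16 | cyclopropane-fused γ-lactone with the isobutyryl group on C11 | C=C[C@]1(C)[C@H](O[Si](C)(C)C(C)(C)C)[C@H]2OC(=O)[C@]3(C(=O)C(C)C)[C@H]2[C@@H]3[C@H]1C(C)(C)O[Si](CC)(CC)CC | intermediate
17 | dihydrofuran-fused lactone (O6 on C6, β) | C=C[C@]1(C)[C@H](O[Si](C)(C)C(C)(C)C)[C@H]2OC(=O)C3=C(C(C)C)O[C@H]([C@@H]23)[C@H]1C(C)(C)O[Si](CC)(CC)CC | intermediate
18 | bromo hemiketal (C11–Br; hemiketal carbon an anomeric mixture) | C=C[C@]1(C)[C@H](O[Si](C)(C)C(C)(C)C)[C@H]2OC(=O)[C@]3(Br)[C@H]2[C@@H](OC3(O)C(C)C)[C@H]1C(C)(C)O[Si](CC)(CC)CC | intermediate
19 | hemiketal, ring form of the C6-hydroxy α-isobutyryl lactone (C11–H; hemiketal carbon an anomeric mixture) | C=C[C@]1(C)[C@H](O[Si](C)(C)C(C)(C)C)[C@H]2OC(=O)[C@@H]3[C@H]2[C@@H](OC3(O)C(C)C)[C@H]1C(C)(C)O[Si](CC)(CC)CC | intermediate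
20 | sodium enolate of the open C6-hydroxy α-isobutyryl lactone | C=C[C@]1(C)[C@H](O[Si](C)(C)C(C)(C)C)[C@H]2OC(=O)C(=C([O-])C(C)C)[C@H]2[C@@H](O)[C@H]1C(C)(C)O[Si](CC)(CC)CC.[Na+] | intermediate
21 | C11-methyl hemiketal, ring form of the C6-hydroxy α-methyl-α-isobutyryl lactone (methyl convex; hemiketal carbon an anomeric mixture) | C=C[C@]1(C)[C@H](O[Si](C)(C)C(C)(C)C)[C@H]2OC(=O)[C@]3(C)[C@H]2[C@@H](OC3(O)C(C)C)[C@H]1C(C)(C)O[Si](CC)(CC)CC | intermediate
22 | α-methyl lactone with C6 β-isobutyrate, carbinol as triethylsilyl ether | C=C[C@]1(C)[C@H](O[Si](C)(C)C(C)(C)C)[C@H]2OC(=O)[C@H](C)[C@H]2[C@@H](OC(=O)C(C)C)[C@H]1C(C)(C)O[Si](CC)(CC)CC | intermediate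
23 | α-methyl lactone with C6 β-isobutyrate and free tertiary carbinol | C=C[C@]1(C)[C@H](O[Si](C)(C)C(C)(C)C)[C@H]2OC(=O)[C@H](C)[C@H]2[C@@H](OC(=O)C(C)C)[C@H]1C(C)(C)O | intermediate
24 | C5 isopropenyl lactone | C=C[C@]1(C)[C@H](O[Si](C)(C)C(C)(C)C)[C@H]2OC(=O)[C@H](C)[C@H]2[C@@H](OC(=O)C(C)C)[C@H]1C(C)=C | intermediate
25 | allylic alcohol (C5 β-(3-hydroxyprop-1-en-2-yl)) | C=C[C@]1(C)[C@H](O[Si](C)(C)C(C)(C)C)[C@H]2OC(=O)[C@H](C)[C@H]2[C@@H](OC(=O)C(C)C)[C@H]1C(=C)CO | intermediate
26 | enal, O9 TBS ether of the target | C=C[C@]1(C)[C@H](O[Si](C)(C)C(C)(C)C)[C@H]2OC(=O)[C@H](C)[C@H]2[C@@H](OC(=O)C(C)C)[C@H]1C(=C)C=O | intermediate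
27 | target CNP0198892.2 | C=C[C@]1(C)[C@H](O)[C@H]2OC(=O)[C@H](C)[C@H]2[C@@H](OC(=O)C(C)C)[C@H]1C(=C)C=O | target

**Totals**

Total step count: 21. Longest linear sequence: 21 steps (1 to 27); 3 and 13 enter as purchased materials.

**Three steps most likely to fail**

Step 12 (ring expansion). Iodide may fail to open this acceptor-only cyclopropane at the secondary carbon C6, or the opened intermediate may eliminate instead of closing through oxygen. The fallback sets out from β-keto ester 14 and comes back at 17. It is an oxidative free-radical cyclisation with Mn(OAc)3·2H2O (trivalent manganese) and Cu(OAc)2 (divalent copper) in acetic acid at 60 °C. The manganese enolate radical at C11 adds 5-exo to C7 on the β face through the same O8 tether; the C6 radical is oxidised by copper and captured by the ketone enol oxygen. This should give the dihydrofuran-fused lactone 17 in one operation, with neither diazo compound nor cyclopropane; no new compound is isolated on the way (F0).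

Step 16 (acyl shift). The hemiketal alkoxide may fail to fragment, or the C6 alkoxide may add to the lactone carbonyl and scramble the two acyl groups between O6 and O8. The fallback sets out from 21 and comes back at 22. K2CO3 in methanol at 0 °C cleaves the non-enolisable β-keto lactone by intermolecular retro-Claisen methanolysis. The isobutyryl group leaves as methyl isobutyrate (any O6 ester formed is methanolysed too), and C11 equilibrates, to give the C6-hydroxy α-methyl lactone F2. Conventional esterification of O6 with isobutyric anhydride, DMAP and pyridine then gives 22.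

Step 6 (epoxidation). Facial selectivity may be poor, because the axial C10 methyl group on the β face opposes the anti-directing C9 silyloxy group. The fallback sets out from carbinol 7 and comes back at 9. Hydroxyl-directed epoxidation with VO(acac)2 and t-BuOOH in CH2Cl2 uses the tertiary hydroxyl, which sits on the β face, to deliver the peroxide to the β face of C7=C8 and give the β-epoxy carbinol F1. Silylation with Et3SiOTf and 2,6-lutidine then gives 9.

**Further compounds**

F1 | step 6 | β-epoxy carbinol (C7–C8 β-epoxide, free C5 β-CMe2OH) | C=C[C@]1(C)[C@H](O[Si](C)(C)C(C)(C)C)[C@H]2O[C@H]2C[C@H]1C(C)(C)O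
F0 | step 12 | none | none
F2 | step 16 | C6-hydroxy α-methyl lactone (C6 β-OH, carbinol as triethylsilyl ether) | C=C[C@]1(C)[C@H](O[Si](C)(C)C(C)(C)C)[C@H]2OC(=O)[C@H](C)[C@H]2[C@@H](O)[C@H]1C(C)(C)O[Si](CC)(CC)CC
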